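**Retrosynthetic overview**

1. Core numbering: bridgeheads C1 and C5; ring A is C1–C2(aryl A)–O3–C4H2–C5 and ring B is C5–C6(aryl B)–O7–C8H2–C1. The route rests on the bridgehead bond C1–C5: with C8 as a carboxyl carbon and C6 as a vinyl CH, the array C1–C8(=O)–O–CH2–C6H=C5 is an allyl ester whose [3,3] shift makes this bond. Because C2–O3–C4 already ties C1 to C5, the shift shrinks a nine-membered lactone to ring A.
2. Ring B is made last: C6–O7 by SN1 cycloetherification of diol 24, C6–aryl B by addition of aryl Grignard reagent 22 to bicyclic lactol 21, and the lactol by oxidative cleavage of the vinyl group of alcohol 18.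
3. Ring A and C1–C5 come from the Ireland–Claisen ring contraction of the (Z)-allylic nine-membered lactone 14 to acid 17, in which C2 passes its configuration to C1 and C5.
4. Lactone 14 comes from Yamaguchi closure of seco acid 12, built from (S)-beta-hydroxy ester 9 (C2 set by Noyori hydrogenation of keto ester 8) and imidate 3 of mono-silylated (Z)-butenediol.
5. Ring order: nine-membered lactone (step 9), ring A (step 10), lactol ring (step 12), reopened in step 13 and closed again as ring B in step 14.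

Key step: step 10

Remark: aryl A is 3-hydroxy-4,5-dimethoxyphenyl (carried as its benzyl ether) and aryl B is 3,4,5-trimethoxyphenyl; both aryl groups of the target lie on the convex face (di-exo), so ring B is closed under equilibrating conditions; 22 is taken as the commercial solution in THF.

**Route**

Step 1
Reactants: 1 (Z)-but-2-ene-1,4-diol
Product: 2 (2Z)-4-[(tert-butyldiphenylsilyl)oxy]but-2-en-1-ol
Conditions: NaH (1.0 equiv), THF, 0 °C; then tBuPh2SiCl (1.0 equiv), 0 °C → rt
Reagents that add atoms: tert-butyl(chloro)diphenylsilane, CC(C)(C)[Si](Cl)(c1ccccc1)c1ccccc1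
Why: Williamson-type O-silylation of the sparingly soluble monosodium alkoxide of a symmetrical diol should stop at the mono-ether, and the bulky silyl group is chosen to survive the acid-catalysed step 7.

Step 2
Reactants: 2 (2Z)-4-[(tert-butyldiphenylsilyl)oxy]but-2-en-1-ol
Product: 3 (2Z)-4-[(tert-butyldiphenylsilyl)oxy]but-2-en-1-yl 2,2,2-trichloroacetimidate
Conditions: Cl3CCN (1.5 equiv), DBU (0.1 equiv), CH2Cl2, 0 °C
Reagents that add atoms: trichloroacetonitrile, N#CC(Cl)(Cl)Cl
Why: Base-catalysed addition of the alcohol to the nitrile (trichloroacetimidate formation) is fast at 0 °C, where the allylic imidate should not yet undergo Overman rearrangement.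

Step 3
Reactants: 4 3-hydroxy-4,5-dimethoxybenzaldehyde
Product: 5 3-(benzyloxy)-4,5-dimethoxybenzaldehyde
Conditions: BnBr, K2CO3, DMF, rt
Reagents that add atoms: benzyl bromide, BrCc1ccccc1
Why: Williamson ether synthesis on the phenoxide installs a group that tolerates the basic, acidic, hydride and organomagnesium steps and is removed at the end without acid.

Step 4
Reactants: 5 3-(benzyloxy)-4,5-dimethoxybenzaldehyde; 6 ethyl acetate
Product: 7 ethyl 3-[3-(benzyloxy)-4,5-dimethoxyphenyl]-3-hydroxypropanoate (racemic)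
Conditions: LiN(iPr)2, 6, THF, −78 °C; then 5; AcOH quench
Reagents that add atoms: none
Why: Aldol addition of the lithium enolate of ethyl acetate to a non-enolisable aryl aldehyde is reliable, and no stereocontrol is needed because the carbinol is oxidised in step 5.

Step 5
Reactants: 7 ethyl 3-[3-(benzyloxy)-4,5-dimethoxyphenyl]-3-hydroxypropanoate (racemic)
Product: 8 ethyl 3-[3-(benzyloxy)-4,5-dimethoxyphenyl]-3-oxopropanoate
Conditions: Dess–Martin periodinane (1.2 equiv), CH2Cl2, 0 °C → rt
Reagents that add atoms: none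
Why: Dess–Martin oxidation converts the secondary benzylic alcohol into the beta-keto ester under neutral conditions that should not dehydrate the aldol.

Step 6
Reactants: 8 ethyl 3-[3-(benzyloxy)-4,5-dimethoxyphenyl]-3-oxopropanoate
Product: 9 ethyl (3S)-3-[3-(benzyloxy)-4,5-dimethoxyphenyl]-3-hydroxypropanoate
Conditions: H2 (10 atm), RuCl2[(R)-BINAP](DMF)n (1 mol%), EtOH, 80 °C
Reagents that add atoms: none
Why: Noyori asymmetric hydrogenation of a beta-keto ester: the ester-chelated ketone is reduced by the ruthenium hydride formed from RuCl2[(R)-BINAP](DMF)n on the face that gives the spatial arrangement of (R)-3-hydroxybutanoate, which for an aryl ketone is the (S)-carbinol at C2, and this homogeneous catalyst should leave the aryl benzyl ether intact.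

Step 7
Reactants: 9 ethyl (3S)-3-[3-(benzyloxy)-4,5-dimethoxyphenyl]-3-hydroxypropanoate; 3 (2Z)-4-[(tert-butyldiphenylsilyl)oxy]but-2-en-1-yl 2,2,2-trichloroacetimidate
Product: 10 ethyl (3S)-3-[3-(benzyloxy)-4,5-dimethoxyphenyl]-3-{[(2Z)-4-[(tert-butyldiphenylsilyl)oxy]but-2-en-1-yl]oxy}propanoate
Conditions: 3 (1.8 equiv), TfOH (5 mol%), cyclohexane–CH2Cl2 (2:1), 0 °C → rt
Reagents that add atoms: none
Why: Acid-catalysed O-alkylation with an allylic trichloroacetimidate forms the O3–C4 bond without the retro-aldol and beta-elimination that a basic Williamson alkylation of a beta-hydroxy ester would bring, and the C2–O bond is not broken, so C2 keeps its configuration.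

Step 8
Reactants: 10 ethyl (3S)-3-[3-(benzyloxy)-4,5-dimethoxyphenyl]-3-{[(2Z)-4-[(tert-butyldiphenylsilyl)oxy]but-2-en-1-yl]oxy}propanoate
Product: 12 (3S)-3-[3-(benzyloxy)-4,5-dimethoxyphenyl]-3-{[(2Z)-4-hydroxybut-2-en-1-yl]oxy}propanoic acid, via hydroxy ester 11 (not isolated)
Conditions: Bu4NF, THF, 0 °C → rt; then LiOH, THF–MeOH–H2O, 0 °C → rt; 1 M HCl to pH 3 at 0 °C
Reagents that add atoms: lithium hydroxide, [Li+].[OH-]
Why: Fluoride desilylation followed by saponification of the ethyl ester should give the hydroxy acid in one operation, since ester hydrolysis at low temperature outpaces beta-elimination and the carboxylate, once formed, can no longer eliminate.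

Step 9
Reactants: 12 (3S)-3-[3-(benzyloxy)-4,5-dimethoxyphenyl]-3-{[(2Z)-4-hydroxybut-2-en-1-yl]oxy}propanoic acid
Product: 14 (4S,7Z)-4-[3-(benzyloxy)-4,5-dimethoxyphenyl]-1,5-dioxacyclonon-7-en-2-one, via mixed anhydride 13 (not isolated)
Conditions: 2,4,6-Cl3C6H2COCl, Et3N, THF, rt; then syringe-pump addition to DMAP, toluene, 80 °C (final 2 mM)
Reagents that add atoms: none
Why: Yamaguchi macrolactonisation: acyl transfer from the mixed anhydride through the acylpyridinium ion to the primary allylic alcohol under high dilution should close the nine-membered ring, in which the (Z)-alkene and the ether oxygen lower the transannular strain.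

Step 10
Reactants: 14 (4S,7Z)-4-[3-(benzyloxy)-4,5-dimethoxyphenyl]-1,5-dioxacyclonon-7-en-2-one
Product: 17 (2S,3S,4R)-2-[3-(benzyloxy)-4,5-dimethoxyphenyl]-4-ethenyloxolane-3-carboxylic acid, via silyl ketene acetal 15 (not isolated), via trimethylsilyl ester 16 (not isolated)
Conditions: Me3SiCl–Et3N (1:1), THF, −100 °C; LiN(iPr)2 (1.3 equiv) added slowly; −100 °C → rt, then 65 °C; 1 M HCl
Reagents that add atoms: none
Why: LiN(iPr)2 removes a C1 proton of 14 with Me3SiCl already present, so the enolate is trapped on oxygen as the endocyclic silyl ketene acetal 15 before it can eject the beta-oxygen O3, and 15 then undergoes a concerted [3,3]-sigmatropic shift that joins C1 to C5, cleaves the allylic C–O bond and gives silyl ester 16, which the acidic work-up hydrolyses to 17. The closest known reaction type is the Ireland–Claisen rearrangement run as a ring contraction of unsaturated oxa-macrolactones to trisubstituted tetrahydrofurans. Ring A (C1–C2–O3–C4–C5) is closed by the new C1–C5 bond in a transannular mode, formally a 5-exo closure of ketene acetal carbon C1 onto alkene carbon C5 with the double bond moving out to the C6 vinyl group. Since both the ketene acetal double bond (ring carbon C2 cis to the allylic ring oxygen) and the (Z)-alkene are endocyclic, C1 and C5 can only meet through a boat-shaped array, which puts carboxyl carbon C8 and vinyl carbon C6 on the same side of the new ring and so fixes C5 relative to C1. The C2 stereocentre selects the face of C1: the conformer with aryl A pseudo-equatorial on the forming oxolane should be preferred, leaving aryl A trans to the carboxyl group and translating (S)-C2 into the C1 and C5 configurations of 17. The step needs O-silylation to beat beta-elimination, which the internal Me3SiCl quench at −100 °C should provide, and 2,3-trans-3,4-cis diastereoselection, which the C2 centre and the ring-bound alkene geometries should provide.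

Step 11
Reactants: 17 (2S,3S,4R)-2-[3-(benzyloxy)-4,5-dimethoxyphenyl]-4-ethenyloxolane-3-carboxylic acid
Product: 18 [(2S,3R,4R)-2-[3-(benzyloxy)-4,5-dimethoxyphenyl]-4-ethenyloxolan-3-yl]methanol
Conditions: LiAlH4, THF, 0 °C → rt; Fieser work-up
Reagents that add atoms: none
Why: LiAlH4 reduction of the carboxylic acid gives the primary alcohol C8H2OH and should leave the isolated vinyl group, the benzyl ether and the oxolane untouched without epimerising C1.

Step 12
Reactants: 18 [(2S,3R,4R)-2-[3-(benzyloxy)-4,5-dimethoxyphenyl]-4-ethenyloxolan-3-yl]methanol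
Product: 21 (3aR,4S,6aR)-4-[3-(benzyloxy)-4,5-dimethoxyphenyl]tetrahydro-1H,3H-furo[3,4-c]furan-1-ol (anomers), via diol 19 (not isolated), via hydroxy aldehyde 20 (not isolated)
Conditions: OsO4 (2 mol%), NaIO4 (4 equiv), 2,6-lutidine, dioxane–H2O (3:1), rt
Reagents that add atoms: osmium tetroxide (oxygen donor, catalytic), O=[Os](=O)(=O)=O; NaIO4 (stoichiometric oxygen source), [Na+].[O-]I(=O)(=O)=O
Why: Lemieux–Johnson oxidative cleavage of the terminal vinyl group gives the C6 aldehyde, which lies cis to C8H2OH and should be trapped at once as the cis-fused five-membered lactol, while the electron-rich arene and the benzyl ether are spared the exposure to ozone.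

Step 13
Reactants: 21 (3aR,4S,6aR)-4-[3-(benzyloxy)-4,5-dimethoxyphenyl]tetrahydro-1H,3H-furo[3,4-c]furan-1-ol (anomers); 22 3,4,5-trimethoxyphenylmagnesium bromide
Product: 24 [(2S,3R,4R)-2-[3-(benzyloxy)-4,5-dimethoxyphenyl]-4-[hydroxy(3,4,5-trimethoxyphenyl)methyl]oxolan-3-yl]methanol (carbinol epimers), via magnesium alkoxide aldehyde 23 (not isolated)
Conditions: 22 (3.5 equiv, 0.5 M in THF), THF, 0 °C → rt; sat. NH4Cl
Reagents that add atoms: none
Why: Grignard addition to a lactol: the first equivalent of 22 deprotonates the hemiacetal, which then reacts through its ring-opened form, the magnesium alkoxide aldehyde 23, with a second equivalent at the C6 carbonyl, and the configuration of the new carbinol is of no consequence because C6 is ionised in step 14.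

Step 14
Reactants: 24 [(2S,3R,4R)-2-[3-(benzyloxy)-4,5-dimethoxyphenyl]-4-[hydroxy(3,4,5-trimethoxyphenyl)methyl]oxolan-3-yl]methanol (carbinol epimers)
Product: 25 (1S,3aR,4S,6aR)-1-[3-(benzyloxy)-4,5-dimethoxyphenyl]-4-(3,4,5-trimethoxyphenyl)tetrahydro-1H,3H-furo[3,4-c]furan
Conditions: BF3·OEt2 (0.3 equiv), CH2Cl2, 0 °C → rt
Reagents that add atoms: none
Why: Acid-mediated SN1 cycloetherification: ionisation of the para-methoxy-stabilised benzylic carbinol at C6 and capture by C8–OH closes ring B as the only possible cis-fused bicycle, and reversible ionisation should place aryl B on the convex face trans to C4, the thermodynamically favoured di-exo arrangement that sets C6 as (S).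

Step 15
Reactants: 25 (1S,3aR,4S,6aR)-1-[3-(benzyloxy)-4,5-dimethoxyphenyl]-4-(3,4,5-trimethoxyphenyl)tetrahydro-1H,3H-furo[3,4-c]furan
Product: 26 5-[(1S,3aR,4S,6aR)-4-(3,4,5-trimethoxyphenyl)tetrahydro-1H,3H-furo[3,4-c]furan-1-yl]-2,3-dimethoxyphenol
Conditions: H2 (1 atm), 10% Pd/C, EtOAc, rt, stopped at full conversion
Reagents that add atoms: none
Why: Catalytic hydrogenolysis of the aryl benzyl ether in neutral ethyl acetate should be much faster than cleavage of the two cyclic benzylic C–O bonds of the furofuran, so the phenol is released without ring opening.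

**Compound list**

1 | (Z)-but-2-ene-1,4-diol | OC/C=C\CO | starting material
2 | (2Z)-4-[(tert-butyldiphenylsilyl)oxy]but-2-en-1-ol | OC/C=C\CO[Si](c1ccccc1)(c1ccccc1)C(C)(C)C | intermediate
3 | (2Z)-4-[(tert-butyldiphenylsilyl)oxy]but-2-en-1-yl 2,2,2-trichloroacetimidate | N=C(OC/C=C\CO[Si](c1ccccc1)(c1ccccc1)C(C)(C)C)C(Cl)(Cl)Cl | intermediate
4 | 3-hydroxy-4,5-dimethoxybenzaldehyde | COc1cc(C=O)cc(O)c1OC | starting material
5 | 3-(benzyloxy)-4,5-dimethoxybenzaldehyde | COc1cc(C=O)cc(OCc2ccccc2)c1OC | intermediate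
6 | ethyl acetate | CCOC(C)=O | starting material
7 | ethyl 3-[3-(benzyloxy)-4,5-dimethoxyphenyl]-3-hydroxypropanoate (racemic) | COc1cc(C(O)CC(=O)OCC)cc(OCc2ccccc2)c1OC | intermediate
8 | ethyl 3-[3-(benzyloxy)-4,5-dimethoxyphenyl]-3-oxopropanoate | COc1cc(C(=O)CC(=O)OCC)cc(OCc2ccccc2)c1OC | intermediate
9 | ethyl (3S)-3-[3-(benzyloxy)-4,5-dimethoxyphenyl]-3-hydroxypropanoate | COc1cc([C@@H](O)CC(=O)OCC)cc(OCc2ccccc2)c1OC | intermediate
10 | ethyl (3S)-3-[3-(benzyloxy)-4,5-dimethoxyphenyl]-3-{[(2Z)-4-[(tert-butyldiphenylsilyl)oxy]but-2-en-1-yl]oxy}propanoate | COc1cc([C@@H](OC/C=C\CO[Si](c2ccccc2)(c2ccccc2)C(C)(C)C)CC(=O)OCC)cc(OCc2ccccc2)c1OC | intermediate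
11 | ethyl (3S)-3-[3-(benzyloxy)-4,5-dimethoxyphenyl]-3-{[(2Z)-4-hydroxybut-2-en-1-yl]oxy}propanoate (hydroxy ester) | COc1cc([C@@H](OC/C=C\CO)CC(=O)OCC)cc(OCc2ccccc2)c1OC | intermediate
12 | (3S)-3-[3-(benzyloxy)-4,5-dimethoxyphenyl]-3-{[(2Z)-4-hydroxybut-2-en-1-yl]oxy}propanoic acid | COc1cc([C@@H](OC/C=C\CO)CC(O)=O)cc(OCc2ccccc2)c1OC | intermediate
13 | mixed anhydride of 12 with 2,4,6-trichlorobenzoic acid | COc1cc([C@@H](OC/C=C\CO)CC(=O)OC(=O)c2c(Cl)cc(Cl)cc2Cl)cc(OCc2ccccc2)c1OC | intermediate
14 | (4S,7Z)-4-[3-(benzyloxy)-4,5-dimethoxyphenyl]-1,5-dioxacyclonon-7-en-2-one | COc1cc([C@@H]2CC(=O)OC/C=C\CO2)cc(OCc2ccccc2)c1OC | intermediate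
15 | (2E,4S,7Z)-4-[3-(benzyloxy)-4,5-dimethoxyphenyl]-2-[(trimethylsilyl)oxy]-1,5-dioxacyclonona-2,7-diene (silyl ketene acetal, ring carbon C4 cis to O1) | COc1cc([C@@H]2/C=C(/O[Si](C)(C)C)OC/C=C\CO2)cc(OCc2ccccc2)c1OC | intermediate
16 | trimethylsilyl (2S,3S,4R)-2-[3-(benzyloxy)-4,5-dimethoxyphenyl]-4-ethenyloxolane-3-carboxylate | COc1cc([C@H]2OC[C@H](C=C)[C@@H]2C(=O)O[Si](C)(C)C)cc(OCc2ccccc2)c1OC | intermediate
17 | (2S,3S,4R)-2-[3-(benzyloxy)-4,5-dimethoxyphenyl]-4-ethenyloxolane-3-carboxylic acid (2,3-trans-3,4-cis) | COc1cc([C@H]2OC[C@H](C=C)[C@@H]2C(O)=O)cc(OCc2ccccc2)c1OC | intermediate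
18 | [(2S,3R,4R)-2-[3-(benzyloxy)-4,5-dimethoxyphenyl]-4-ethenyloxolan-3-yl]methanol | COc1cc([C@H]2OC[C@H](C=C)[C@@H]2CO)cc(OCc2ccccc2)c1OC | intermediate
19 | 1-[(3R,4R,5S)-5-[3-(benzyloxy)-4,5-dimethoxyphenyl]-4-(hydroxymethyl)oxolan-3-yl]ethane-1,2-diol (carbinol epimers) | COc1cc([C@H]2OC[C@H](C(O)CO)[C@@H]2CO)cc(OCc2ccccc2)c1OC | intermediate
20 | (3R,4R,5S)-5-[3-(benzyloxy)-4,5-dimethoxyphenyl]-4-(hydroxymethyl)oxolane-3-carbaldehyde (hydroxy aldehyde) | COc1cc([C@H]2OC[C@H](C=O)[C@@H]2CO)cc(OCc2ccccc2)c1OC | intermediate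
21 | (3aR,4S,6aR)-4-[3-(benzyloxy)-4,5-dimethoxyphenyl]tetrahydro-1H,3H-furo[3,4-c]furan-1-ol (anomers) | COc1cc([C@H]2OC[C@H]3[C@@H]2COC3O)cc(OCc2ccccc2)c1OC | intermediate
22 | 3,4,5-trimethoxyphenylmagnesium bromide | COc1cc([Mg]Br)cc(OC)c1OC | starting material
23 | bromomagnesium [(2S,3R,4R)-2-[3-(benzyloxy)-4,5-dimethoxyphenyl]-4-formyloxolan-3-yl]methanolate (magnesium alkoxide aldehyde) | COc1cc([C@H]2OC[C@H](C=O)[C@@H]2CO[Mg]Br)cc(OCc2ccccc2)c1OC | intermediate
24 | [(2S,3R,4R)-2-[3-(benzyloxy)-4,5-dimethoxyphenyl]-4-[hydroxy(3,4,5-trimethoxyphenyl)methyl]oxolan-3-yl]methanol (carbinol epimers) | COc1cc([C@H]2OC[C@H](C(O)c3cc(OC)c(OC)c(OC)c3)[C@@H]2CO)cc(OCc2ccccc2)c1OC | intermediate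
25 | (1S,3aR,4S,6aR)-1-[3-(benzyloxy)-4,5-dimethoxyphenyl]-4-(3,4,5-trimethoxyphenyl)tetrahydro-1H,3H-furo[3,4-c]furan | COc1cc([C@H]2OC[C@H]3[C@@H]2CO[C@@H]3c2cc(OC)c(OC)c(OC)c2)cc(OCc2ccccc2)c1OC | intermediate
26 | 5-[(1S,3aR,4S,6aR)-4-(3,4,5-trimethoxyphenyl)tetrahydro-1H,3H-furo[3,4-c]furan-1-yl]-2,3-dimethoxyphenol | COc1cc([C@H]2OC[C@H]3[C@@H]2CO[C@@H]3c2cc(OC)c(OC)c(OC)c2)cc(O)c1OC | target

**Step count**

Total step count: 15. Longest linear sequence: 13 steps (steps 3 to 15, from aldehyde 4); steps 1 and 2 make the imidate branch.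

**Steps most likely to fail**

Step 10 (key step). What may go wrong: expulsion of the beta-alkoxide O3 from the lithium enolate, opening the ring to a cinnamate, if deprotonation outruns silylation; or erosion of the boat preference, giving mixtures at C1 and C5. The fallback replaces the ring contraction by an acyclic dianionic ester-enolate Claisen rearrangement, in which the beta-oxygen is a lithium alkoxide and cannot leave. It sets out from keto ester 8 and alcohol 2 and comes back at alcohol 18. Keto ester 8 would be hydrogenated with RuCl2[(S)-BINAP](DMF)n to ethyl (3R)-3-[3-(benzyloxy)-4,5-dimethoxyphenyl]-3-hydroxypropanoate F1; the opposite carbinol is needed because C1 is now installed anti to the carbinol and C2 is set again later. Transesterification with alcohol 2 (Ti(OEt)4 cat., toluene, 110 °C) would give (2Z)-4-[(tert-butyldiphenylsilyl)oxy]but-2-en-1-yl (3R)-3-[3-(benzyloxy)-4,5-dimethoxyphenyl]-3-hydroxypropanoate F2. Double deprotonation (LiN(iPr)2, 2.5 equiv, THF, −78 → 50 °C; dilute HCl) should give, through the chelated dilithium enolate and a chair transition state, (2S,3R)-2-{(R)-[3-(benzyloxy)-4,5-dimethoxyphenyl](hydroxy)methyl}-3-{[(tert-butyldiphenylsilyl)oxy]methyl}pent-4-enoic acid F3; C1–C5 is formed here, with C1 anti to the carbinol in the Fráter–Seebach sense and C5 fixed by the (Z)-alkene, which is the C1/C5 configuration of 18. LiAlH4 would reduce the acid to (2R,3R)-2-{(R)-[3-(benzyloxy)-4,5-dimethoxyphenyl](hydroxy)methyl}-3-{[(tert-butyldiphenylsilyl)oxy]methyl}pent-4-en-1-ol F4, and Bu4NF would give (2R,3R)-2-{(R)-[3-(benzyloxy)-4,5-dimethoxyphenyl](hydroxy)methyl}-3-ethenylbutane-1,4-diol F5. BF3·OEt2 (cat., CH2Cl2, 0 °C) would then ionise the benzylic carbinol at C2, and capture by C4–OH (five-membered ring preferred over the oxetane from C8–OH) should close ring A with aryl A trans to C8H2OH, giving alcohol 18.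

Step 9. What may go wrong: intermolecular acylation (diolide and oligomers) competing with closure of the medium ring, or beta-elimination of the activated acyl intermediate under DMAP at elevated temperature. The fallback activates the alcohol instead of the acid: Mitsunobu macrolactonisation of seco acid 12 (PPh3, diisopropyl azodicarboxylate, toluene–THF, slow addition, 0 °C → rt), in which the carboxylate, which cannot eliminate, displaces the primary allylic oxyphosphonium group. It sets out from 12 and comes back at lactone 14; it makes no new compound (F0).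

Step 7. What may go wrong: acid-promoted ionisation of the electron-rich benzylic carbinol (racemisation at C2, dehydration to the cinnamate), or allyl-cation scrambling of the imidate (E/Z isomerisation, branched ether). The fallback replaces the cationic imidate transfer by a neutral halide-abstraction SN2 alkylation. It sets out from alcohol 2 and hydroxy ester 9 and comes back at ether 10. Alcohol 2 would be converted (CBr4, PPh3, CH2Cl2, 0 °C) into (Z)-[(4-bromobut-2-en-1-yl)oxy](tert-butyl)diphenylsilane F6, and 9 would be alkylated with F6 and Ag2O (CaSO4, Et2O, dark, rt) to give 10.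

**Further compounds**

F1 | step 10 | ethyl (3R)-3-[3-(benzyloxy)-4,5-dimethoxyphenyl]-3-hydroxypropanoate | COc1cc([C@H](O)CC(=O)OCC)cc(OCc2ccccc2)c1OC
F2 | step 10 | (2Z)-4-[(tert-butyldiphenylsilyl)oxy]but-2-en-1-yl (3R)-3-[3-(benzyloxy)-4,5-dimethoxyphenyl]-3-hydroxypropanoate | COc1cc([C@H](O)CC(=O)OC/C=C\CO[Si](c2ccccc2)(c2ccccc2)C(C)(C)C)cc(OCc2ccccc2)c1OC
F3 | step 10 | (2S,3R)-2-{(R)-[3-(benzyloxy)-4,5-dimethoxyphenyl](hydroxy)methyl}-3-{[(tert-butyldiphenylsilyl)oxy]methyl}pent-4-enoic acid | COc1cc([C@H](O)[C@@H](C(O)=O)[C@@H](C=C)CO[Si](c2ccccc2)(c2ccccc2)C(C)(C)C)cc(OCc2ccccc2)c1OC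
F4 | step 10 | (2R,3R)-2-{(R)-[3-(benzyloxy)-4,5-dimethoxyphenyl](hydroxy)methyl}-3-{[(tert-butyldiphenylsilyl)oxy]methyl}pent-4-en-1-ol | COc1cc([C@H](O)[C@@H](CO)[C@@H](C=C)CO[Si](c2ccccc2)(c2ccccc2)C(C)(C)C)cc(OCc2ccccc2)c1OC
F5 | step 10 | (2R,3R)-2-{(R)-[3-(benzyloxy)-4,5-dimethoxyphenyl](hydroxy)methyl}-3-ethenylbutane-1,4-diol | COc1cc([C@H](O)[C@@H](CO)[C@@H](C=C)CO)cc(OCc2ccccc2)c1OC
F0 | step 9 | none | none
F6 | step 7 | (Z)-[(4-bromobut-2-en-1-yl)oxy](tert-butyl)diphenylsilane | BrC/C=C\CO[Si](c1ccccc1)(c1ccccc1)C(C)(C)C
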